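The numbering is germacrane: C1/C10 oxirane, C4=C5 enoate (C15 ester), C7 isopropenyl, C9 acetate, C14 isobutyrate. Everything rests on disconnecting C1–C2 of the ten-membered carbocycle one oxidation level below the oxirane. There C1 is the vinylic end of an E C1=C10 olefin and C2 is a plain CH2. An intramolecular Negishi alkenyl–alkyl coupling closes the ring in one operation with retention of geometry. It exploits the cis C3/C6 arrangement on C4=C5, which folds the chain. It also uses a temporary 1,3-dioxane across O9/O14 that fixes iodine cis to C14. The precursor is an open-chain alkenyl iodide/alkyl iodide built from (R)-carvone by excision of its C2. Sharpless epoxidation then sets C1 and C10.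

Key step: step 10

Remark on locants: the germacrane locants above are used for all intermediates. The target is 1R,7S,9S,10S. C4=C5 is E by CIP (CO2Me trans to C6, so C3 is cis to C6). On the oxirane C2 is cis to C14.

Assumption: the (R)-diphenylprolinol-derived oxazaborolidinium salt is taken to direct addition to the Re face of the C9 aldehyde in step 4. If the sense is the opposite, its enantiomer is used.

Compounds 1, 6 and 12 are commercial.

Step 1
Reactants: 1 (R)-(−)-carvone
Product: 2 (1R,4R,6R)-1-methyl-4-(prop-1-en-2-yl)-7-oxabicyclo[4.1.0]heptan-2-one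
Conditions: 35% aq H2O2, NaOH (cat.), MeOH, 0 °C
Reagents that add atoms: hydrogen peroxide OO
Why: Weitz–Scheffer nucleophilic epoxidation touches only the enone, and hydroperoxide adds anti to the isopropenyl group (both new centres are erased in step 2).

Step 2
Reactants: 2 carvone epoxide
Product: 4 (3R)-5-oxo-3-(prop-1-en-2-yl)pentanoic acid, via trans-diol ketone 3 (not isolated)
Conditions: 5% aq H2SO4, THF, 0 °C to rt; then NaIO4, THF–H2O, rt
Reagents that add atoms: water O; sodium periodate [Na+].[O-]I(=O)(=O)=O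
Why: Acid-catalysed epoxide hydrolysis and Malaprade-type periodate cleavage of the α,β-dihydroxy ketone excise carvone C2 with its methyl as acetic acid, so the former carbonyl becomes the acid (C5) and carvone C3 the aldehyde (C9), while the stereocentre (C7) is untouched.

Step 3
Reactants: 4 (3R)-5-oxo-3-(prop-1-en-2-yl)pentanoic acid
Product: 5 methyl (3R)-5-oxo-3-(prop-1-en-2-yl)pentanoate
Conditions: MeI, KHCO3, DMF, rt
Reagents that add atoms: iodomethane CI
Why: SN2 O-alkylation of the carboxylate under bicarbonate conditions is too mild to enolise the aldehyde.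

Step 4
Reactants: 5 methyl (3R)-5-oxo-3-(prop-1-en-2-yl)pentanoate; 6 ethyl propiolate
Product: 10 ethyl (2Z)-3-iodo-2-[(2S,4R)-6-oxo-4-(prop-1-en-2-yl)oxan-2-yl]prop-2-enoate, via silyl iodoallenolate 7 (not isolated), via silyl ether adduct 8 (not isolated), via hydroxy diester 9 (not isolated)
Conditions: Me3SiI, (R)-3,3-diphenyl-1-(o-tolyl)tetrahydropyrrolo[1,2-c][1,3,2]oxazaborole·HNTf2 (20 mol %), CH2Cl2, −78 °C; 1 M HCl, THF, 0 °C; then CSA (cat.), CH2Cl2, rt
Reagents that add atoms: iodotrimethylsilane C[Si](C)(C)I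
Why: In this asymmetric three-component β-iodo Morita–Baylis–Hillman-type reaction, catalyst-controlled Re-face addition of the in situ iodoallenolate sets 9S, the kinetic adduct is the Z iodoacrylate (I cis to C14, trans to C9), and acid-catalysed lactonisation ties O9 to C5 in a temporary δ-lactone.

Step 5
Reactants: 10 iodoacrylate δ-lactone
Product: 11 (4R,6S)-6-[(1E)-3-hydroxy-1-iodoprop-1-en-2-yl]-4-(prop-1-en-2-yl)oxan-2-ol (anomer mixture)
Conditions: i-Bu2AlH (3.5 equiv), CH2Cl2, −78 °C; aq potassium sodium tartrate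
Reagents that add atoms: none
Why: Aluminium hydride reduction at −78 °C stops at the stable aluminium hemiacetal for the lactone but carries the conjugated ester through to the allylic alcohol, so C5 and C14 reach their required oxidation levels together and the alkenyl iodide is inert.

Step 6
Reactants: 11 lactol; 12 3-(triphenyl-λ5-phosphanylidene)oxolan-2-one
Product: 13 (3E)-3-[(3S,5S,6E)-5-hydroxy-6-(hydroxymethyl)-7-iodo-3-(prop-1-en-2-yl)hept-6-en-1-ylidene]oxolan-2-one
Conditions: toluene, PhCO2H (cat.), 90 °C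
Reagents that add atoms: none
Why: Wittig olefination of the open hydroxy-aldehyde tautomer with the stabilised cyclic ylide gives the E-alkylidene lactone (C6 trans to C15, cis to C3), brings in C15, C4, C3 and C2 at once, and frees O9.

Step 7
Reactants: 13 diol lactone
Product: 14 (3E)-3-[(3S)-3-{[(4S,5E)-5-(iodomethylidene)-2,2-dimethyl-1,3-dioxan-4-yl]methyl}-4-methylpent-4-en-1-ylidene]oxolan-2-one
Conditions: Me2C(OMe)2, PPTS (cat.), CH2Cl2, rt
Reagents that add atoms: 2,2-dimethoxypropane COC(C)(C)OC
Why: Acid-catalysed transketalisation closes the six-membered ketal over the only 1,3-diol (O9/O14), masking both allylic oxygens as non-ionisable ethers.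

Step 8
Reactants: 14 acetonide lactone
Product: 16 methyl (2E,5S)-2-(2-hydroxyethyl)-5-{[(4S,5E)-5-(iodomethylidene)-2,2-dimethyl-1,3-dioxan-4-yl]methyl}-6-methylhepta-2,6-dienoate, via potassium carboxylate 15 (not isolated)
Conditions: KOH (1.05 equiv), THF–MeOH–H2O, rt; evaporate; MeI, DMF, rt
Reagents that add atoms: potassium hydroxide [K+].[OH-]; iodomethane CI
Why: Saponification followed by SN2 alkylation of the dry carboxylate turns the lactone carbonyl into the C15 methyl ester before relactonisation can occur and leaves the hydroxyl on C2.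

Step 9
Reactants: 16 hydroxy ester
Product: 17 methyl (2E,5S)-2-(2-iodoethyl)-5-{[(4S,5E)-5-(iodomethylidene)-2,2-dimethyl-1,3-dioxan-4-yl]methyl}-6-methylhepta-2,6-dienoate
Conditions: I2, PPh3, imidazole, CH2Cl2, 0 °C
Reagents that add atoms: iodine II
Why: Appel-type iodination displaces the activated primary C2 oxygen by SN2, and the imidazole buffer keeps the ketal intact.

Step 10
Reactants: 17 alkenyl iodide/alkyl iodide
Product: 19 methyl (1(10)E,4E,7S,9S)-9,14-(isopropylidenedioxy)germacra-1(10),4,11-trien-15-oate, via C2 alkylzinc iodide 18 (not isolated)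
Conditions: Zn dust, LiCl, THF, 25 °C; then syringe-pump addition to PdCl2(dppf) (10 mol %), THF, 45 °C, final concentration about 1 mM
Reagents that add atoms: none
Why: Zinc inserts selectively into the primary sp3 C2–I bond (the alkenyl C1–I bond is inert at 25 °C), zerovalent palladium then adds oxidatively to C1–I with retention, intramolecular transmetalation gives an eleven-membered palladacycle, and reductive elimination forms C1–C2. The reaction type is the Negishi alkenyl–alkyl cross-coupling, run intramolecularly under pseudo-high dilution. One ring is closed, the ten-membered carbocycle C1–C10, by end-to-end macrocyclisation of the open chain, and the pre-existing dioxane ends up fused at C9–C10. No stereocentre is created: the E geometry of C1=C10 (C2 cis to C14) is inherited from the alkenyl iodide, and C7 and C9 are untouched. The step needs cyclisation to beat oligomerisation and β-hydride elimination, which is secured by the cis C3/C6 arrangement on the C4=C5 enoate and the rigid 5-alkylidene-1,3-dioxane bringing C2 and C1 together, by slow addition that keeps the zinc reagent dilute, and by the wide-bite-angle dppf ligand that speeds reductive elimination. Allylic C–O ionisation is avoided because O9 and O14 are ketal ethers and not esters.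

Step 11
Reactants: 19 macrocyclic acetonide
Product: 20 methyl (1(10)E,4E,7S,9S)-9,14-dihydroxygermacra-1(10),4,11-trien-15-oate
Conditions: AcOH–THF–H2O (3:1:1), 35 °C
Reagents that add atoms: none
Why: Mild acid-catalysed ketal hydrolysis should spare the ring because the enoate olefin and the doubly oxygen-flanked C1=C10 olefin are too electron-poor for transannular protonation.

Step 12
Reactants: 20 macrocyclic diol
Product: 22 methyl (1(10)E,4E,7S,9S)-9-acetoxy-14-hydroxygermacra-1(10),4,11-trien-15-oate, via cyclic orthoacetate 21 (not isolated)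
Conditions: MeC(OMe)3, CSA (cat.), CH2Cl2, rt; then 80% aq AcOH, 0 °C
Reagents that add atoms: trimethyl orthoacetate COC(C)(OC)OC; water O
Why: In this orthoester-mediated monoacylation the cyclic hemiorthoester collapses kinetically by releasing the less hindered primary O14, so the acetate stays on the secondary O9.

Step 13
Reactants: 22 9-acetate allylic alcohol
Product: 23 methyl (1R,4E,7S,9S,10S)-9-acetoxy-1,10-epoxy-14-hydroxygermacra-4,11-dien-15-oate
Conditions: Ti(OiPr)4 (20 mol %), L-(+)-diethyl tartrate (24 mol %), t-BuOOH, 4 Å molecular sieves, CH2Cl2, −20 °C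
Reagents that add atoms: tert-butyl hydroperoxide CC(C)(C)OO
Why: In the Katsuki–Sharpless asymmetric epoxidation O14-bound titanium reaches only the allylic C1=C10 olefin, the L-(+)-tartrate selects the face that gives 1R,10S, syn addition to the E olefin keeps C2 cis to C14, and rotation of the olefin through the ring lets both planar-chiral conformers funnel into one product.

Step 14
Reactants: 23 epoxy alcohol
Product: 24 target, methyl (1R,4E,7S,9S,10S)-9-acetoxy-1,10-epoxy-14-(isobutyryloxy)germacra-4,11-dien-15-oate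
Conditions: (i-PrCO)2O, Et3N, DMAP (cat.), CH2Cl2, 0 °C
Reagents that add atoms: isobutyric anhydride CC(C)C(=O)OC(=O)C(C)C
Why: DMAP-catalysed acylation of the only free hydroxyl takes place under chloride-free, non-acidic conditions that leave the oxirane closed.

Compound list
1 | (R)-(−)-carvone | CC1=CC[C@H](CC1=O)C(C)=C | starting material
2 | (1R,4R,6R)-1-methyl-4-(prop-1-en-2-yl)-7-oxabicyclo[4.1.0]heptan-2-one | C=C(C)[C@@H]1C[C@H]2O[C@@]2(C)C(=O)C1 | intermediate
3 | (2R,3S,5R)-2,3-dihydroxy-2-methyl-5-(prop-1-en-2-yl)cyclohexan-1-one | C=C(C)[C@@H]1C[C@H](O)[C@@](C)(O)C(=O)C1 | intermediate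
4 | (3R)-5-oxo-3-(prop-1-en-2-yl)pentanoic acid | OC(=O)C[C@@H](CC=O)C(C)=C | intermediate
5 | methyl (3R)-5-oxo-3-(prop-1-en-2-yl)pentanoate | COC(=O)C[C@@H](CC=O)C(C)=C | intermediate
6 | ethyl propiolate | C#CC(=O)OCC | starting material
7 | 1-ethoxy-3-iodo-1-(trimethylsilyloxy)propa-1,2-diene | CCOC(=C=CI)O[Si](C)(C)C | intermediate
8 | 1-ethyl 7-methyl (2Z,3S,5R)-2-(iodomethylidene)-5-(prop-1-en-2-yl)-3-(trimethylsilyloxy)heptanedioate | COC(=O)C[C@@H](C[C@H](O[Si](C)(C)C)/C(=C/I)C(=O)OCC)C(C)=C | intermediate
9 | 1-ethyl 7-methyl (2Z,3S,5R)-3-hydroxy-2-(iodomethylidene)-5-(prop-1-en-2-yl)heptanedioate | COC(=O)C[C@@H](C[C@H](O)/C(=C/I)C(=O)OCC)C(C)=C | intermediate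
10 | ethyl (2Z)-3-iodo-2-[(2S,4R)-6-oxo-4-(prop-1-en-2-yl)oxan-2-yl]prop-2-enoate | O=C1C[C@H](C(C)=C)C[C@H](O1)/C(=C/I)C(=O)OCC | intermediate
11 | (4R,6S)-6-[(1E)-3-hydroxy-1-iodoprop-1-en-2-yl]-4-(prop-1-en-2-yl)oxan-2-ol (anomer mixture) | OC1C[C@H](C(C)=C)C[C@H](O1)/C(=C/I)CO | intermediate
12 | 3-(triphenyl-λ5-phosphanylidene)oxolan-2-one | O=C1OCCC1=P(c1ccccc1)(c1ccccc1)c1ccccc1 | starting material
13 | (3E)-3-[(3S,5S,6E)-5-hydroxy-6-(hydroxymethyl)-7-iodo-3-(prop-1-en-2-yl)hept-6-en-1-ylidene]oxolan-2-one | O=C1OCC/C1=C\C[C@@H](C[C@H](O)/C(=C/I)CO)C(C)=C | intermediate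
14 | (3E)-3-[(3S)-3-{[(4S,5E)-5-(iodomethylidene)-2,2-dimethyl-1,3-dioxan-4-yl]methyl}-4-methylpent-4-en-1-ylidene]oxolan-2-one | O=C1OCC/C1=C\C[C@@H](C[C@@H]2OC(C)(C)OC/C2=C\I)C(C)=C | intermediate
15 | potassium (2E,5S)-2-(2-hydroxyethyl)-5-{[(4S,5E)-5-(iodomethylidene)-2,2-dimethyl-1,3-dioxan-4-yl]methyl}-6-methylhepta-2,6-dienoate | OCC/C(C(=O)[O-])=C\C[C@@H](C[C@@H]1OC(C)(C)OC/C1=C\I)C(C)=C.[K+] | intermediate
16 | methyl (2E,5S)-2-(2-hydroxyethyl)-5-{[(4S,5E)-5-(iodomethylidene)-2,2-dimethyl-1,3-dioxan-4-yl]methyl}-6-methylhepta-2,6-dienoate | OCC/C(C(=O)OC)=C\C[C@@H](C[C@@H]1OC(C)(C)OC/C1=C\I)C(C)=C | intermediate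
17 | methyl (2E,5S)-2-(2-iodoethyl)-5-{[(4S,5E)-5-(iodomethylidene)-2,2-dimethyl-1,3-dioxan-4-yl]methyl}-6-methylhepta-2,6-dienoate | ICC/C(C(=O)OC)=C\C[C@@H](C[C@@H]1OC(C)(C)OC/C1=C\I)C(C)=C | intermediate
18 | C2 alkylzinc iodide derived from 17 (alkenyl iodide intact) | I[Zn]CC/C(C(=O)OC)=C\C[C@@H](C[C@@H]1OC(C)(C)OC/C1=C\I)C(C)=C | intermediate
19 | methyl (1(10)E,4E,7S,9S)-9,14-(isopropylidenedioxy)germacra-1(10),4,11-trien-15-oate | C=C(C)[C@H]1C/C=C(/C(=O)OC)CC/C=C2\COC(C)(C)O[C@H]2C1 | intermediate
20 | methyl (1(10)E,4E,7S,9S)-9,14-dihydroxygermacra-1(10),4,11-trien-15-oate | C=C(C)[C@H]1C/C=C(/C(=O)OC)CC/C=C(\CO)[C@@H](O)C1 | intermediate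
21 | 9,14-O-(1-methoxyethylidene) cyclic orthoacetate of 20 (epimers at the orthoester carbon) | C=C(C)[C@H]1C/C=C(/C(=O)OC)CC/C=C2\COC(C)(OC)O[C@H]2C1 | intermediate
22 | methyl (1(10)E,4E,7S,9S)-9-acetoxy-14-hydroxygermacra-1(10),4,11-trien-15-oate | C=C(C)[C@H]1C/C=C(/C(=O)OC)CC/C=C(\CO)[C@@H](OC(C)=O)C1 | intermediate
23 | methyl (1R,4E,7S,9S,10S)-9-acetoxy-1,10-epoxy-14-hydroxygermacra-4,11-dien-15-oate | C=C(C)[C@H]1C/C=C(/C(=O)OC)CC[C@H]2O[C@]2(CO)[C@@H](OC(C)=O)C1 | intermediate
24 | methyl (1R,4E,7S,9S,10S)-9-acetoxy-1,10-epoxy-14-(isobutyryloxy)germacra-4,11-dien-15-oate | C=C(C)[C@H]1C/C=C(/C(=O)OC)CC[C@H]2O[C@]2(COC(=O)C(C)C)[C@@H](OC(C)=O)C1 | target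

Total step count: 14. Longest linear sequence: 14 steps, from 1 to 24.

Steps most likely to fail

Step 10. Intermolecular transmetalation (oligomerisation), protodezincation or β-hydride elimination at the alkylpalladium stage may outrun closure of the strained E-olefin ring. The fallback sets out from 16 and comes back at 19. It closes the same bond by carbonyl addition instead of cross-coupling. Alcohol 16 is oxidised with buffered Dess–Martin periodinane to the aldehyde F1. This is cyclised at once by a Nozaki–Hiyama–Kishi reaction (CrCl2, catalytic NiCl2, DMSO, high dilution) to the C2 allylic alcohol F2, whose carbinol epimers are of no consequence. Acetylation (Ac2O, pyridine) gives the allylic acetate F3. Pd(PPh3)4-catalysed reduction with Bu3SnH then delivers hydride to the less hindered C2 terminus of the allyl complex and gives 19.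

Step 13. Facial selectivity may be poor if tartrate control opposes the preferred planar-chiral conformer. Turnover may be slow at the hindered, cis-substituted allylic alcohol, and the acetyl group may migrate from O9 to O14 on titanium. The fallback sets out from 22 and comes back at 23. It replaces reagent control by substrate control. In a hydroxyl-directed epoxidation with VO(acac)2 and t-BuOOH (CH2Cl2, 0 °C), the O14-bound vanadium peroxide can reach only the outer face of the E olefin in the conformer that keeps the C9 acetate pseudo-equatorial. This path makes no further compound F0.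

Step 12. The hemiorthoester may collapse with poor regioselectivity, or the acetyl group may later migrate to the primary oxygen, which would put the acetate on O14. The fallback sets out from 20 and comes back at 22. It differentiates the two hydroxyls by protection instead of by orthoester collapse. Selective silylation of the primary alcohol (TBSCl, imidazole, CH2Cl2, 0 °C) gives the 14-silyl ether F4. Acetylation (Ac2O, DMAP, pyridine) gives the 9-acetate silyl ether F5. HF·pyridine in THF then releases 22.

Further compounds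
F1 | step 10 | methyl (2E,5S)-5-{[(4S,5E)-5-(iodomethylidene)-2,2-dimethyl-1,3-dioxan-4-yl]methyl}-6-methyl-2-(2-oxoethyl)hepta-2,6-dienoate | O=CC/C(C(=O)OC)=C\C[C@@H](C[C@@H]1OC(C)(C)OC/C1=C\I)C(C)=C
F2 | step 10 | methyl (1(10)E,4E,7S,9S)-2-hydroxy-9,14-(isopropylidenedioxy)germacra-1(10),4,11-trien-15-oate (C2 epimers) | C=C(C)[C@H]1C/C=C(/C(=O)OC)CC(O)/C=C2\COC(C)(C)O[C@H]2C1
F3 | step 10 | methyl (1(10)E,4E,7S,9S)-2-acetoxy-9,14-(isopropylidenedioxy)germacra-1(10),4,11-trien-15-oate (C2 epimers) | C=C(C)[C@H]1C/C=C(/C(=O)OC)CC(OC(C)=O)/C=C2\COC(C)(C)O[C@H]2C1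
F0 | step 13 | none | none
F4 | step 12 | methyl (1(10)E,4E,7S,9S)-14-(tert-butyldimethylsilyloxy)-9-hydroxygermacra-1(10),4,11-trien-15-oate | C=C(C)[C@H]1C/C=C(/C(=O)OC)CC/C=C(\CO[Si](C)(C)C(C)(C)C)[C@@H](O)C1
F5 | step 12 | methyl (1(10)E,4E,7S,9S)-9-acetoxy-14-(tert-butyldimethylsilyloxy)germacra-1(10),4,11-trien-15-oate | C=C(C)[C@H]1C/C=C(/C(=O)OC)CC/C=C(\CO[Si](C)(C)C(C)(C)C)[C@@H](OC(C)=O)C1
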